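## Retrosynthetic overview

1. Target ⇐ phenol deacetylation, Markovnikov H–Br addition to a C15 isopropenyl group, and anti bromohydrin formation at the 10E-alkene of a bicyclic macrolide.
2. Cyclohexene ring (C2–C7 bond, C6–Br) ⇐ transannular, anodically triggered bromonium cyclisation of a 19-membered 2E,6E,10E-triene macrolactone (key step).
3. Macrolactone ⇐ seco-acid (ester bond to O14); seco-acid ⇐ B-alkyl Suzuki coupling (C9–C10) of an aryl geranyl-diene with an (S)-vinyl iodide.
4. Vinyl iodide ⇐ L-glutamic-acid-derived lactone ester (the only purchased stereocentre, C14); aryl diene ⇐ methyl 4-hydroxybenzoate + geranyl bromide.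
5. Ring order: 19-membered macrolactone first, then the cyclohexene by transannular closure, which contracts it to the 15-membered macrolide.

Assumptions: positions use geranylgeranyl numbering (C1 = benzylic CH2, C14 = CH–O, C15 = CMe2Br, C16 = the C15 methyl that is =CH2 in intermediates). The target SMILES is read as 6S,7S,10R,11S,14S. Ethyl (S)-5-oxotetrahydrofuran-2-carboxylate (made from L-glutamic acid) is taken as purchasable.

## Route

**Step 1**
Reactants: 1 methyl 4-hydroxybenzoate; 2 geranyl bromide
Product: 3 methyl 3-[(2E)-3,7-dimethylocta-2,6-dien-1-yl]-4-hydroxybenzoate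
Conditions: NaH, toluene, 0 °C → rt; 2 (0.8 equiv)
Reagents that add atoms: none (both partners are numbered reactants)
Why: ortho C-alkylation of the sodium phenoxide in a non-polar solvent (SN2 at the allylic bromide, para position blocked) keeps the 2E geometry; the O-geranyl ether is a separable by-product.

**Step 2**
Reactants: 3
Product: 4 methyl 3-[(2E,6E)-3,7-dimethyl-8-oxoocta-2,6-dien-1-yl]-4-hydroxybenzoate
Conditions: SeO2 (cat.), t-BuOOH, salicylic acid (cat.), CH2Cl2, rt; then MnO2, CH2Cl2
Reagents that add atoms: selenium dioxide O=[Se]=O; tert-butyl hydroperoxide CC(C)(C)OO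
Why: Sharpless SeO2 allylic oxidation (ene/[2,3]) selects the E-methyl of the terminal isopropylidene group, and MnO2 converges the alcohol/aldehyde mixture to the E-enal.

**Step 3**
Reactants: 4
Product: 5 methyl 3-[(2E,6E)-3,7-dimethylnona-2,6,8-trien-1-yl]-4-hydroxybenzoate
Conditions: Ph3PCH3Br, KHMDS (2.5 equiv), THF, −78 → 0 °C
Reagents that add atoms: methyltriphenylphosphonium bromide C[P+](c1ccccc1)(c1ccccc1)c1ccccc1.[Br-]
Why: Wittig methylenation of the enal gives the terminal 1,3-diene; excess ylide covers the phenol and the ester and alkene geometries are untouched.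

**Step 4**
Reactants: 6 ethyl (2S)-5-oxooxolane-2-carboxylate
Product: 7 (5S)-5-(2-hydroxypropan-2-yl)oxolan-2-one
Conditions: MeMgBr (2.2 equiv), THF, −78 → −20 °C; NH4Cl
Reagents that add atoms: methylmagnesium bromide C[Mg]Br
Why: Grignard double addition to the α-alkoxy ester, which is more electrophilic than the γ-lactone at low temperature; the C–H stereocentre (future C14) is not touched.

**Step 5**
Reactants: 7
Product: 8 (5S)-5-(prop-1-en-2-yl)oxolan-2-one
Conditions: POCl3, pyridine, 0 °C → rt
Reagents that add atoms: none
Why: E2 dehydration of the tertiary alcohol through its dichlorophosphate removes a methyl hydrogen (the ring C–H next to oxygen is deactivated), giving the isopropenyl group without touching the stereocentre.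

**Step 6**
Reactants: 8
Product: 9 (3S)-2-methylhept-1-en-6-yn-3-ol
Conditions: DIBAL-H, CH2Cl2, −78 °C; then MeOH, K2CO3, Ohira–Bestmann reagent, rt
Reagents that add atoms: dimethyl (1-diazo-2-oxopropyl)phosphonate COP(=O)(OC)C(=[N+]=[N-])C(C)=O
Why: lactone-to-lactol reduction followed by Seyferth–Gilbert (Ohira–Bestmann) homologation of the open hydroxy-aldehyde gives the terminal alkyne; the carbinol centre is not epimerisable.

**Step 7**
Reactants: 9
Product: 10 (3S,6E)-7-iodo-2,6-dimethylhepta-1,6-dien-3-ol
Conditions: Me3Al (3 equiv), Cp2ZrCl2 (0.25 equiv), CH2Cl2, 0 °C → rt; then I2, THF, −30 °C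
Reagents that add atoms: trimethylaluminium C[Al](C)C; iodine II
Why: Negishi Zr-catalysed carboalumination (syn Me–Al addition, Me to the internal carbon) and iodinolysis with retention fix the future 10E geometry.

**Step 8**
Reactants: 5; 10
Product: 11 methyl 4-hydroxy-3-[(2E,6E,10E,14S)-14-hydroxy-3,7,11,15-tetramethylhexadeca-2,6,10,15-tetraen-1-yl]benzoate
Conditions: 5, 9-BBN, THF, 0 °C → rt; then aq. K3PO4, 10, Pd(dppf)Cl2, AsPh3, DMF, rt
Reagents that add atoms: none (9-BBN delivers only H to C8; boron is lost)
Why: 9-BBN hydroborates only the terminal vinyl of the diene (B at C9), and B-alkyl Suzuki–Miyaura coupling with the vinyl iodide forms C9–C10 with retention of alkene geometry.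

**Step 9**
Reactants: 11
Product: 12 4-acetoxy-3-[(2E,6E,10E,14S)-14-hydroxy-3,7,11,15-tetramethylhexadeca-2,6,10,15-tetraen-1-yl]benzoic acid
Conditions: LiOH, THF/MeOH/H2O, 50 °C; then Ac2O, aq. NaOH (pH 9–10), 0 °C; H3O+
Reagents that add atoms: lithium hydroxide [Li+].[OH-]; acetic anhydride CC(=O)OC(C)=O
Why: saponification, then selective acetylation of the phenoxide in aqueous base (the alcohol and carboxylate are not acetylated); the acetate later blocks chroman formation and ring bromination.

**Step 10**
Reactants: 12
Product: 13 19-membered macrolactone of 12 (carboxyl esterified to O14; 4-acetoxy-1,3-phenylene bridged by the C1–C14 chain; 2E,6E,10E; 14S; isopropenyl on C14)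
Conditions: MNBA, DMAP, Et3N, CH2Cl2 (1 mM, slow addition), rt
Reagents that add atoms: none
Why: Shiina macrolactonisation at high dilution acylates the single secondary allylic hydroxyl with retention at C14.

**Step 11**
Reactants: 13
Product: 14 (6S,7S,14S)-bicyclic 15-membered macrolide: new C2–C7 bond; cyclohexene C2=C3(Me)–C4H2–C5H2–C6H(Br)–C7(Me); benzylic C1H2 on C2; 10E-alkene; isopropenyl on C14; aryl acetate
Conditions: undivided cell, graphite(+)/Pt(−), n-Bu4NBr (1.05 equiv), Et2S (20 mol %), n-Bu4NPF6 (0.1 M), CH2Cl2/HFIP 4:1, 2 mA cm−2, 2.2 F mol−1, −20 °C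
Reagents that add atoms: tetrabutylammonium bromide CCCC[N+](CCCC)(CCCC)CCCC.[Br-]
Why: Proposed new method: anodic oxidation of bromide gives Br2, which diethyl sulfide captures as a bromosulfonium carrier (Et2S–Br+) in ionising, non-nucleophilic HFIP. Br+ is passed reversibly between the alkenes, and the 6,7-bromonium is drained because the neighbouring 2,3-alkene attacks C7 through C2 in a chair-like anti addition (Br to the 6Si face, C2 to the 7Re face, giving 6S,7S). The C3 cation loses H-2 to give the tetrasubstituted alkene, while the cathode reduces the released proton so no HBr builds up; the low steady-state Br2/Br− level suppresses dibromide. Facial selectivity is substrate control relayed from the purchased C14 centre, whose exo isopropenyl group biases the fold of the 19-membered ring. Closest known chemistry: anodic bromide oxidation for alkene bromofunctionalisation, and reagent-based (BDSB, TBCO) bromonium polyene cyclisations.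

**Step 12**
Reactants: 14
Product: 15 (6S,7S,10R,11S,14S)-10-bromo-11-hydroxy derivative of 14 (bromohydrin; ring alkene, isopropenyl and aryl acetate retained)
Conditions: NBS (1.05 equiv), acetone/H2O 4:1, 0 °C
Reagents that add atoms: N-bromosuccinimide O=C1CCC(=O)N1Br; water O
Why: bromohydrin formation by anti, Markovnikov opening of a bromonium ion: Br+ adds to the exposed Re face of C10 and water opens at tertiary C11 from its Si face, giving 10R,11S under control of the rigid bicyclic macrolide. The ring alkene is shielded by quaternary C7 and the isopropenyl alkene is deactivated by the allylic ester.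

**Step 13**
Reactants: 15
Product: 16 bromophycolide A O-acetate (C15 = CMe2Br)
Conditions: Co(acac)2, t-BuOOH, Et3SiH, TsBr, n-PrOH/CH2Cl2, rt
Reagents that add atoms: p-toluenesulfonyl bromide Cc1ccc(cc1)S(=O)(=O)Br
Why: cobalt-hydride HAT Markovnikov hydrobromination: H• adds to the CH2 terminus of the 1,1-disubstituted alkene and the tertiary C15 radical abstracts Br from TsBr; the hindered tetrasubstituted alkene is inert and no stereocentre is formed.

**Step 14**
Reactants: 16
Product: 17 bromophycolide A
Conditions: NH4OAc, MeOH/H2O, rt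
Reagents that add atoms: none
Why: neutral cleavage of the activated aryl acetate leaves the alkyl benzoate lactone, the bromohydrin (no base, so no epoxide) and the tertiary bromide intact.

## Compound list

1 | methyl 4-hydroxybenzoate | COC(=O)c1ccc(O)cc1 | starting material
2 | geranyl bromide | CC(C)=CCC/C(C)=C/CBr | starting material
3 | methyl 3-geranyl-4-hydroxybenzoate | COC(=O)c1ccc(O)c(C/C=C(\C)CCC=C(C)C)c1 | intermediate
4 | methyl 3-[(2E,6E)-3,7-dimethyl-8-oxoocta-2,6-dienyl]-4-hydroxybenzoate | COC(=O)c1ccc(O)c(C/C=C(\C)CC/C=C(\C)C=O)c1 | intermediate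
5 | methyl 3-[(2E,6E)-3,7-dimethylnona-2,6,8-trienyl]-4-hydroxybenzoate | COC(=O)c1ccc(O)c(C/C=C(\C)CC/C=C(\C)C=C)c1 | intermediate
6 | ethyl (2S)-5-oxooxolane-2-carboxylate | CCOC(=O)[C@@H]1CCC(=O)O1 | starting material
7 | (5S)-5-(2-hydroxypropan-2-yl)oxolan-2-one | CC(C)(O)[C@@H]1CCC(=O)O1 | intermediate
8 | (5S)-5-(prop-1-en-2-yl)oxolan-2-one | CC(=C)[C@@H]1CCC(=O)O1 | intermediate
9 | (3S)-2-methylhept-1-en-6-yn-3-ol | CC(=C)[C@@H](O)CCC#C | intermediate
10 | (3S,6E)-7-iodo-2,6-dimethylhepta-1,6-dien-3-ol | CC(=C)[C@@H](O)CC/C(C)=C/I | intermediate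
11 | methyl 4-hydroxy-3-[(2E,6E,10E,14S)-14-hydroxy-3,7,11,15-tetramethylhexadeca-2,6,10,15-tetraenyl]benzoate | COC(=O)c1ccc(O)c(C/C=C(\C)CC/C=C(\C)CC/C=C(\C)CC[C@H](O)C(C)=C)c1 | intermediate
12 | 4-acetoxy seco-acid (14S) | CC(=O)Oc1ccc(C(=O)O)cc1C/C=C(\C)CC/C=C(\C)CC/C=C(\C)CC[C@H](O)C(C)=C | intermediate
13 | 19-membered triene macrolactone (14S) | CC(=O)Oc1ccc(C2=O)cc1C/C=C(\C)CC/C=C(\C)CC/C=C(\C)CC[C@H](O2)C(C)=C | intermediate
14 | (6S,7S,14S)-6-bromo bicyclic macrolide, 10E-alkene, 14-isopropenyl, O-acetate | CC1=C2Cc3cc(ccc3OC(C)=O)C(=O)O[C@H](C(C)=C)CC/C(C)=C/CC[C@]2(C)[C@@H](Br)CC1 | intermediate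
15 | (6S,7S,10R,11S,14S)-6,10-dibromo-11-hydroxy, 14-isopropenyl, O-acetate | CC1=C2Cc3cc(ccc3OC(C)=O)C(=O)O[C@H](C(C)=C)CC[C@](C)(O)[C@H](Br)CC[C@]2(C)[C@@H](Br)CC1 | intermediate
16 | bromophycolide A O-acetate | CC1=C2Cc3cc(ccc3OC(C)=O)C(=O)O[C@H](C(C)(C)Br)CC[C@](C)(O)[C@H](Br)CC[C@]2(C)[C@@H](Br)CC1 | intermediate
17 | bromophycolide A | CC1=C2Cc3cc(ccc3O)C(=O)O[C@H](C(C)(C)Br)CC[C@](C)(O)[C@H](Br)CC[C@]2(C)[C@@H](Br)CC1 | target

## Summary

Total steps: 14. Longest linear sequence: 11 (6 → 7 → 8 → 9 → 10 → 11 → 12 → 13 → 14 → 15 → 16 → 17).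

The sense of the two macrocycle-relayed facial selectivities (steps 11 and 12) is assumed, not modelled; it is the main uncertainty of the route.

Steps most likely to fail:

1. **Step 11 (proposed new electrochemical transannular bromocyclisation).** Risks are Br+ capture through the 10,11-alkene instead of the 6,7-alkene, the wrong sense of the C14 → C6/C7 relay, and proton loss giving tri- or exocyclic alkene isomers. Fallback (known chemistry, no electrode): Hg(OTf)2·PhNMe2 transannular mercuricyclisation of 13 to the C6 organomercurial, then bromodemercuration (Br2/LiBr, pyridine); or the preformed bromosulfonium reagent BDSB in MeNO2 at −25 °C.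

2. **Step 12 (bromohydrin).** Risks are competing attack on the tetrasubstituted ring alkene and the wrong exposed face. Fallback: a two-step epoxidation (buffered m-CPBA, −20 °C) and SN2 bromide opening at C10 (Li2NiBr4 or LiBr/AcOH). From the same exposed face this gives the opposite facial pairing to NBS/H2O, so one of the two sequences should give 10R,11S.

3. **Step 13 (late-stage HAT hydrobromination).** Risks are radical side reactions and incomplete selectivity on a polybrominated substrate. Fallback: drop the isopropenyl handle by omitting step 5 and carrying the C15 tertiary alcohol through steps 6–10 (lactonisation is selective for the secondary OH). Then convert it to the tertiary bromide by benzoate-assisted substitution (TMSBr, 2-methyl-2-butene, CH2Cl2, −20 °C) before steps 11–12.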